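## Retrosynthetic overview

1. Target 22 ← ortho-selective O-demethylation of trimethoxyphenyl ketone 21 ← palladium-mediated opening/alkenylation of aryl cyclobutanol 19 (one cyclobutane bond becomes the cis acyl/prenyl pair) ← aryllithium 18 + cyclobutanone 12.
2. Key step: 12 ← one-carbon ring expansion of the cis-fused cyclopentanone 7 (1,2-shift of a ring CH2 onto a diazo carbon), run as a ring-enlarging methyl-olefination that creates the cyclohexene and its C(Me)=CH unit.
3. 7 ← conjugate phenylation of bicyclic enone 5 ← enone–alkene [2+2] photocycloaddition of silyl ether 2 with 1,1-dimethoxyethene, then elimination.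
4. Aryl unit: resorcinol 13 → 1,3,5-trimethoxybenzene 17 (methylation, C–H borylation/oxidation, methylation).
5. Ring order: arene bought; cyclobutane built on the five-membered ring; five-membered ring expanded to the cyclohexene; cyclobutane opened last.

Assumption: 1 (R enantiomer, ≥98% ee), 3, 6 (THF solution), 8 (hexane solution), 13 and 20 are bought; 1 is the only source of absolute configuration.

## Route

Step 1
Reactants: 1 (R)-4-hydroxycyclopent-2-en-1-one
Product: 2 (R)-4-[(tert-butyldimethylsilyl)oxy]cyclopent-2-en-1-one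
Conditions: TBSCl, imidazole, DMF, 0 °C to rt
Reagents that add atoms: tert-butyldimethylsilyl chloride, CC(C)(C)[Si](C)(C)Cl
Why: Routine imidazole-mediated silylation of the secondary alcohol (stereocentre untouched); the bulky silyl ether steers the next step and later serves as leaving group.

Step 2
Reactants: 2 (R)-4-[(tert-butyldimethylsilyl)oxy]cyclopent-2-en-1-one; 3 1,1-dimethoxyethene
Product: 5 (1S,5S)-6,6-dimethoxybicyclo[3.2.0]hept-3-en-2-one, via silyloxy photoadduct 4 (not isolated)
Conditions: hν (350 nm), 3 (10 equiv), MeCN, −20 °C; then DBU, CH2Cl2, rt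
Reagents that add atoms: none
Why: Enone–alkene [2+2] photocycloaddition through the triplet 1,4-biradical gives the head-to-tail (acetal carbon on the β-carbon), cis-fused adduct on the face opposite the silyloxy group, which sets both ring-fusion centres (future C1 and C2), and DBU then expels silanolate (E1cB) to give enone 5.

Step 3
Reactants: 5 (1S,5S)-6,6-dimethoxybicyclo[3.2.0]hept-3-en-2-one; 6 phenylmagnesium bromide
Product: 7 (1S,4R,5S)-6,6-dimethoxy-4-phenylbicyclo[3.2.0]heptan-2-one
Conditions: PhMgBr, CuBr·SMe2 (10 mol%), THF, −40 °C; aqueous work-up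
Reagents that add atoms: none
Why: Copper-catalysed conjugate (1,4-) addition of the Grignard reagent occurs on the convex face of the cis-fused bicycle, trans to the cyclobutane bond at C5, and sets the phenyl-bearing centre (future C6).

Step 4
Reactants: 7 (1S,4R,5S)-6,6-dimethoxy-4-phenylbicyclo[3.2.0]heptan-2-one; 8 (trimethylsilyl)diazomethane
Product: 12 (1S,5R,6R)-2-methyl-5-phenylbicyclo[4.2.0]oct-2-en-7-one, via C-silyl ketone 9 (not isolated), via hydroxysilane 10 (not isolated), via alkene ketal 11 (not isolated)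
Conditions: 8 (1.5 equiv), Sc(CF3COCHCOCF3)3 (5 mol%), toluene, 0 °C; cannulate into MeLi/CeCl3 (3 equiv), THF, −78 °C; then 1 M H2SO4, THF, rt
Reagents that add atoms: methyllithium, [Li]C (methyl group); water, O (carbonyl oxygen of 12)
Why: Proposed new method: a one-flask ring-enlarging methyl-olefination in which trivalent scandium activates the cyclopentanone, the diazo carbon adds to C=O and the less substituted ring CH2 (C3) migrates to it with loss of N2 (Tiffeneau–Demjanov-type 1,2-shift), the chelating diketonate ligands holding back the 1,3-Brook shift so that C-silyl ketone 9 survives; MeCeCl2 then adds to its carbonyl and acid-triggered Peterson elimination of hydroxysilane 10 puts the double bond exactly between the old carbonyl carbon and the inserted carbon, while the same acid unmasks the cyclobutanone; the closest known reactions are the scandium-catalysed (trimethylsilyl)diazomethane homologation of cycloalkanones to β-keto silanes and the Peterson olefination, which have not been merged nor shown on a cis-fused bicyclo[3.2.0]heptan-2-one carrying a ketal; no stereocentre is made and the three existing ones are not touched.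

Step 5
Reactants: 13 resorcinol
Product: 14 1,3-dimethoxybenzene
Conditions: MeI, K2CO3, acetone, reflux
Reagents that add atoms: iodomethane, CI
Why: Williamson O-methylation (SN2) of both phenols.

Step 6
Reactants: 14 1,3-dimethoxybenzene
Product: 16 3,5-dimethoxyphenol, via aryl boronate 15 (not isolated)
Conditions: [Ir(OMe)(cod)]2 (1 mol%), 4,4′-di-tert-butyl-2,2′-bipyridine (2 mol%), B2pin2 (0.55 equiv), THF, 80 °C; then KHSO5 (as 2KHSO5·KHSO4·K2SO4), acetone/H2O, rt
Reagents that add atoms: bis(pinacolato)diboron, CC1(C)OB(OC1(C)C)B1OC(C)(C)C(C)(C)O1 (boryl group of 15); potassium peroxymonosulfate, [K+].OOS(=O)(=O)[O-] (hydroxyl oxygen of 16)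
Why: Sterically governed iridium-catalysed aromatic C–H borylation takes place at C5, the only C–H not next to a methoxy group, and peroxide oxidation of the C–B bond gives the phenol.

Step 7
Reactants: 16 3,5-dimethoxyphenol
Product: 17 1,3,5-trimethoxybenzene
Conditions: MeI, K2CO3, acetone, reflux
Reagents that add atoms: iodomethane, CI
Why: Williamson O-methylation (SN2).

Step 8
Reactants: 17 1,3,5-trimethoxybenzene; 12 (1S,5R,6R)-2-methyl-5-phenylbicyclo[4.2.0]oct-2-en-7-one
Product: 19 (1S,5R,6R,7R)-2-methyl-5-phenyl-7-(2,4,6-trimethoxyphenyl)bicyclo[4.2.0]oct-2-en-7-ol, via trimethoxyphenyllithium 18 (not isolated)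
Conditions: 17, n-BuLi, TMEDA, THF, 0 °C to rt; then 12, −78 °C; aqueous work-up (pH 7–8)
Reagents that add atoms: n-butyllithium, [Li]CCCC (lithium of 18 only)
Why: Directed ortho-lithiation between two methoxy groups gives 18, which adds 1,2 to the strained, poorly enolisable cyclobutanone from its convex face; the new carbinol centre is destroyed in step 9.

Step 9
Reactants: 19 (1S,5R,6R,7R)-2-methyl-5-phenyl-7-(2,4,6-trimethoxyphenyl)bicyclo[4.2.0]oct-2-en-7-ol; 20 1-bromo-2-methylprop-1-ene
Product: 21 [(1R,2S,6R)-3-methyl-2-(3-methylbut-2-en-1-yl)-6-phenylcyclohex-3-en-1-yl](2,4,6-trimethoxyphenyl)methanone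
Conditions: Pd(OAc)2 (5 mol%), XPhos (10 mol%), Cs2CO3, toluene, 90 °C
Reagents that add atoms: none
Why: Palladium-catalysed ring-opening cross-coupling of a tert-cyclobutanol: after oxidative addition of 20 to zerovalent palladium the palladium alkoxide undergoes strain-driven β-carbon elimination at the less hindered CH2–C(OH) bond, which unveils the aryl ketone on C1, and C(sp3)–C(sp2) reductive elimination completes the prenyl group on C2; neither ring stereocentre is touched, so the cis ring fusion becomes the cis acyl/prenyl pair.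

Step 10
Reactants: 21 [(1R,2S,6R)-3-methyl-2-(3-methylbut-2-en-1-yl)-6-phenylcyclohex-3-en-1-yl](2,4,6-trimethoxyphenyl)methanone
Product: 22 (2-hydroxy-4,6-dimethoxyphenyl)[(1R,2S,6R)-3-methyl-2-(3-methylbut-2-en-1-yl)-6-phenylcyclohex-3-en-1-yl]methanone
Conditions: BCl3 (1.2 equiv), CH2Cl2, −78 to 0 °C; then H2O
Reagents that add atoms: none
Why: Chelation-controlled Lewis-acid ether cleavage: BCl3 bound to the ketone oxygen removes only one ortho methyl group (as MeCl) and leaves the other methoxy groups and both alkenes.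

## Compound list

1 | (R)-4-hydroxycyclopent-2-en-1-one | O=C1C=C[C@H](O)C1 | starting material
2 | (R)-4-[(tert-butyldimethylsilyl)oxy]cyclopent-2-en-1-one | O=C1C=C[C@H](O[Si](C)(C)C(C)(C)C)C1 | intermediate
3 | 1,1-dimethoxyethene | C=C(OC)OC | starting material
4 | (1S,4R,5R)-4-[(tert-butyldimethylsilyl)oxy]-6,6-dimethoxybicyclo[3.2.0]heptan-2-one (cis-fused, silyloxy group trans to the cyclobutane) | O=C1C[C@@H](O[Si](C)(C)C(C)(C)C)[C@H]2[C@@H]1CC2(OC)OC | intermediate (not isolated)
5 | (1S,5S)-6,6-dimethoxybicyclo[3.2.0]hept-3-en-2-one | O=C1C=C[C@H]2[C@@H]1CC2(OC)OC | intermediate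
6 | phenylmagnesium bromide | Br[Mg]c1ccccc1 | starting material
7 | (1S,4R,5S)-6,6-dimethoxy-4-phenylbicyclo[3.2.0]heptan-2-one (cis-fused, phenyl trans to the cyclobutane) | O=C1C[C@@H](c2ccccc2)[C@H]3[C@@H]1CC3(OC)OC | intermediate
8 | (trimethylsilyl)diazomethane | C[Si](C)(C)C=[N+]=[N-] | starting material
9 | (1S,5R,6S)-7,7-dimethoxy-5-phenyl-3-(trimethylsilyl)bicyclo[4.2.0]octan-2-one (C3 epimers) | O=C1C([Si](C)(C)C)C[C@@H](c2ccccc2)[C@H]3[C@@H]1CC3(OC)OC | intermediate (not isolated)
10 | (1S,5R,6S)-7,7-dimethoxy-2-methyl-5-phenyl-3-(trimethylsilyl)bicyclo[4.2.0]octan-2-ol (epimers at C2 and C3) | CC1(O)C([Si](C)(C)C)C[C@@H](c2ccccc2)[C@H]3[C@@H]1CC3(OC)OC | intermediate (not isolated)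
11 | (1S,5R,6R)-7,7-dimethoxy-2-methyl-5-phenylbicyclo[4.2.0]oct-2-ene | CC1=CC[C@@H](c2ccccc2)[C@H]3[C@@H]1CC3(OC)OC | intermediate (not isolated)
12 | (1S,5R,6R)-2-methyl-5-phenylbicyclo[4.2.0]oct-2-en-7-one | O=C1C[C@@H]2C(C)=CC[C@@H](c3ccccc3)[C@H]12 | intermediate
13 | resorcinol (benzene-1,3-diol) | Oc1cccc(O)c1 | starting material
14 | 1,3-dimethoxybenzene | COc1cccc(OC)c1 | intermediate
15 | 2-(3,5-dimethoxyphenyl)-4,4,5,5-tetramethyl-1,3,2-dioxaborolane | COc1cc(OC)cc(B2OC(C)(C)C(C)(C)O2)c1 | intermediate (not isolated)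
16 | 3,5-dimethoxyphenol | COc1cc(O)cc(OC)c1 | intermediate
17 | 1,3,5-trimethoxybenzene | COc1cc(OC)cc(OC)c1 | intermediate
18 | 2,4,6-trimethoxyphenyllithium | [Li]c1c(OC)cc(OC)cc1OC | intermediate (not isolated)
19 | (1S,5R,6R,7R)-2-methyl-5-phenyl-7-(2,4,6-trimethoxyphenyl)bicyclo[4.2.0]oct-2-en-7-ol (aryl cis to the ring-fusion hydrogens) | COc1cc(OC)c([C@@]2(O)C[C@@H]3C(C)=CC[C@@H](c4ccccc4)[C@H]23)c(OC)c1 | intermediate
20 | 1-bromo-2-methylprop-1-ene | CC(C)=CBr | starting material
21 | [(1R,2S,6R)-3-methyl-2-(3-methylbut-2-en-1-yl)-6-phenylcyclohex-3-en-1-yl](2,4,6-trimethoxyphenyl)methanone | COc1cc(OC)c(C(=O)[C@@H]2[C@H](CC=C(C)C)C(C)=CC[C@H]2c2ccccc2)c(OC)c1 | intermediate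
22 | (2-hydroxy-4,6-dimethoxyphenyl)[(1R,2S,6R)-3-methyl-2-(3-methylbut-2-en-1-yl)-6-phenylcyclohex-3-en-1-yl]methanone | COc1cc(O)c(C(=O)[C@@H]2[C@H](CC=C(C)C)C(C)=CC[C@H]2c2ccccc2)c(OC)c1 | target

## Count and risks

Total steps: 10. Longest linear sequence: 7 (steps 1–4 and 8–10); the arene branch (steps 5–7) joins at step 8.

Steps most likely to fail:

Step 4 (the proposed new step). Risks:
- migration of the ring-fusion carbon instead of CH2;
- early Brook shift to the enol silane;
- enolisation of 9 instead of methyl addition;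
- a cyclobutylcarbinyl shift competing with the Peterson elimination;
- loss of the ketal to the Lewis acid.

The fallback uses known chemistry, sets out from 7 and comes back at 11. Homologation of 7 with (trimethylsilyl)diazomethane and catalytic Sc(OTf)3 in toluene gives, after 1,3-Brook shift, the regiodefined enol silane (1S,5R,6S)-[(7,7-dimethoxy-5-phenylbicyclo[4.2.0]oct-2-en-2-yl)oxy]trimethylsilane F3. MeLi in THF at 0 °C cleaves it to the lithium enolate, which N-phenylbis(trifluoromethanesulfonimide) traps as (1S,5R,6S)-7,7-dimethoxy-5-phenylbicyclo[4.2.0]oct-2-en-2-yl trifluoromethanesulfonate F4. Coupling of F4 with MeMgBr and catalytic Fe(acac)3 in THF/N-methylpyrrolidone at −30 °C gives 11, now isolated, which is hydrolysed to 12 with dilute acid as in step 4. The alkene then comes from a cross-coupling and not from addition/elimination.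

Step 9. Risks:
- β-carbon elimination toward the ring-fusion carbon;
- β-hydride elimination of the primary alkylpalladium;
- sluggish alkoxide formation at the crowded, acid-sensitive carbinol;
- base epimerisation at C1.

The fallback avoids the cyclobutanol, sets out from 12 and comes back at 21.
- The enolate of 12 (LiN(SiMe3)2, THF, −78 °C, formed on the CH2 side) is hydroxylated with 2-(phenylsulfonyl)-3-phenyloxaziridine to (1S,5R,6S)-8-hydroxy-2-methyl-5-phenylbicyclo[4.2.0]oct-2-en-7-one F5 (C8 epimers).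
- Pb(OAc)4 in methanol/benzene cleaves the ketol to methyl (1S,2S,6R)-2-formyl-3-methyl-6-phenylcyclohex-3-ene-1-carboxylate F6.
- NaBH4 is added at once and the hydroxy ester closes to the cis-fused lactone (3aS,7R,7aS)-4-methyl-7-phenyl-3a,6,7,7a-tetrahydro-2-benzofuran-1(3H)-one F7.
- Aryllithium 18 opens the lactone to [(1S,2S,6R)-2-(hydroxymethyl)-3-methyl-6-phenylcyclohex-3-en-1-yl](2,4,6-trimethoxyphenyl)methanone F8.
- I2, PPh3 and imidazole give [(1S,2S,6R)-2-(iodomethyl)-3-methyl-6-phenylcyclohex-3-en-1-yl](2,4,6-trimethoxyphenyl)methanone F9.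
- Lithium bis(2-methylprop-1-enyl)cuprate (from 20, t-BuLi and CuI) displaces the iodide to give 21.

Step 2. Risks:
- head-to-tail and facial selectivity may be eroded because the acetal carbon is formed next to the silyloxy-bearing carbon;
- the elimination may be incomplete.

The fallback changes the order of events, sets out from 2 and comes back at 7. Copper-catalysed addition of PhMgBr to 2 (anti to the silyloxy group) gives (3S,4R)-4-[(tert-butyldimethylsilyl)oxy]-3-phenylcyclopentan-1-one F1. Brief treatment with DBU at 0 °C gives (R)-4-phenylcyclopent-2-en-1-one F2, used at once because base can move its double bond into conjugation with the phenyl group. Photocycloaddition of F2 with 3 (350 nm, MeCN, −20 °C), head-to-tail and anti to phenyl, gives 7 directly.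

Further compounds
F1 | step 2 | (3S,4R)-4-[(tert-butyldimethylsilyl)oxy]-3-phenylcyclopentan-1-one | O=C1C[C@@H](c2ccccc2)[C@H](O[Si](C)(C)C(C)(C)C)C1
F2 | step 2 | (R)-4-phenylcyclopent-2-en-1-one | O=C1C=C[C@H](c2ccccc2)C1
F3 | step 4 | (1S,5R,6S)-[(7,7-dimethoxy-5-phenylbicyclo[4.2.0]oct-2-en-2-yl)oxy]trimethylsilane | C[Si](C)(C)OC1=CC[C@@H](c2ccccc2)[C@H]3[C@@H]1CC3(OC)OC
F4 | step 4 | (1S,5R,6S)-7,7-dimethoxy-5-phenylbicyclo[4.2.0]oct-2-en-2-yl trifluoromethanesulfonate | O=S(=O)(OC1=CC[C@@H](c2ccccc2)[C@H]3[C@@H]1CC3(OC)OC)C(F)(F)F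
F5 | step 9 | (1S,5R,6S)-8-hydroxy-2-methyl-5-phenylbicyclo[4.2.0]oct-2-en-7-one (C8 epimers) | O=C1C(O)[C@@H]2C(C)=CC[C@@H](c3ccccc3)[C@H]12
F6 | step 9 | methyl (1S,2S,6R)-2-formyl-3-methyl-6-phenylcyclohex-3-ene-1-carboxylate | COC(=O)[C@@H]1[C@H](C=O)C(C)=CC[C@H]1c1ccccc1
F7 | step 9 | (3aS,7R,7aS)-4-methyl-7-phenyl-3a,6,7,7a-tetrahydro-2-benzofuran-1(3H)-one | O=C1OC[C@@H]2C(C)=CC[C@@H](c3ccccc3)[C@H]12
F8 | step 9 | [(1S,2S,6R)-2-(hydroxymethyl)-3-methyl-6-phenylcyclohex-3-en-1-yl](2,4,6-trimethoxyphenyl)methanone | COc1cc(OC)c(C(=O)[C@@H]2[C@H](CO)C(C)=CC[C@H]2c2ccccc2)c(OC)c1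
F9 | step 9 | [(1S,2S,6R)-2-(iodomethyl)-3-methyl-6-phenylcyclohex-3-en-1-yl](2,4,6-trimethoxyphenyl)methanone | COc1cc(OC)c(C(=O)[C@@H]2[C@H](CI)C(C)=CC[C@H]2c2ccccc2)c(OC)c1
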